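In a closed flask of constant volume the substrate charged stays there in some form, yet at 4.00 h the teal run showed 11.3% of it as target and 0.4% as substrate, so 88.3% stood in forms I could not read. I wrote this note for whoever took over the bench.

| flask | substrate | reagent | remark | time |
|---|---|---|---|---|
| violet | 11 mM | 9.5 mM | run made earlier |  |
| teal | 39 mM | 9.5 mM | run made earlier |  |
| grey | 10 mM | 13 mM | run made earlier |  |
| maple | 10 mM | 9.50 mM |  | 5.0 h |
| larch | 20 mM | 3.00 mM |  | 5.0 h |
| oak | 30 mM | 40.0 mM |  | 5.0 h |
| birch | 10 mM | 20.0 mM |  | 5.0 h |
| alder | 15 mM | 3.00 mM |  | 5.0 h |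
| cedar | 10 mM | 2.50 mM |  | 5.0 h |

| run | time / h | target / % | substrate / % |
|---|---|---|---|
| violet | 0.667 | 17.0 | 0.1 |
| violet | 1.33 | 28.1 | 0.5 |
| violet | 2.00 | 34.7 | 0 |
| violet | 3.00 | 41.4 | 0 |
| violet | 4.00 | 45.3 | 0.5 |
| teal | 0.333 | 5.2 | 6.4 |
| teal | 0.833 | 8.3 | 0.4 |
| teal | 1.50 | 10.0 | 0.2 |
| teal | 2.50 | 11.0 | 0 |
| teal | 4.00 | 11.3 | 0.4 |
| grey | 0.333 | 11.3 | 4.4 |
| grey | 0.833 | 25.7 | 0.7 |
| grey | 1.50 | 36.6 | 0 |
| grey | 2.50 | 45.1 | 0.5 |
| grey | 4.00 | 48.1 | 0 |

(readings scatter by 0.5 percentage points)



1. ranking by amount of target, in percent of the substrate charged, from high to low, at 5.0 h (maple / larch / oak / birch / alder / cedar)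
2. the amount of target, in percent of the substrate charged of the flask you put first, at 5.0 h
3. the amount of target, in percent of the substrate charged of the flask you put last, at 5.0 h

At 0.333 h substrate read 6.4% in teal and 4.4% in grey, though teal was charged with 39 mM and grey with 10 mM, so I took its lifetime to be close in both. Target in teal flattened at 4.41 mM from 9.5 mM of reagent, a share of 46.4%. I treated the missing reagent as a correction to one target per reagent, lost in proportion to reagent and to substrate present. For a flask charged with less reagent than substrate, that gave target = reagent charged × exp(−substrate charged/S), and teal gave 50.8 mM for S, the reagent-loss scale: the substrate charge that cuts the reagent reaching target by a factor e. My note gave for 5.0 h cedar near 20.5%, alder near 14.9% and larch near 10.1%, and said to add no reagent, since these figures hold for the charges as written.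

The forecast gave birch > maple > oak > cedar > alder > larch, with 50% first and 6.9% last, and said of teal “so reagent limits”. Its last figure stood below my 10.1%.

The flasks gave maple > birch > oak > cedar > alder > larch, with 48.5% first and 9.20% last.

    substrate → intermediate (k = 0.0850 min⁻¹)
    substrate + reagent → side product A (k = 3.40 M⁻¹ min⁻¹)
    reagent + intermediate → target (k = 1.70 M⁻¹ min⁻¹)
    reagent → decomposition product (k = 1.20 × 10⁻⁴ min⁻¹)
    substrate → side product B (k = 0.0380 min⁻¹)

Larch ended with reagent, the limiting reagent, at 0.191% of its charge beside intermediate at 56.0%. Holding reagent at its charge raised larch's target from 9.20% to 49.4%, so the shrinking supply was the largest single effect, though it made up 44% of what was missing. S had given larch 10.1% against the 9.20%. A neighbour of larch charged with 80 mM of substrate got 0.776% from S and held 0.811% of target.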